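A direct plan would buy ring A complete as 2,4,5-trihydroxybenzaldehyde A1 and carry it as tris-MOM acid A2; ring B would be made as phenacyl bromide A3 (4-O-MOM, 3-O-prenyl) and joined to A2 as phenacyl ester A4.
Base would then have to move the aroyl group of A4 from oxygen to carbon to give 2-hydroxy-1,3-diketone A5, and methanolic HCl would close ring C at O1–C2 and remove four MOM groups in the same flask.
Its weakest step would be that base-induced acyl shift: it would have no close precedent, it would stand at the point of convergence, and ester cleavage and retro-Claisen fragmentation would compete with it.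
The second would be the acidic end game: an allylic aryl (prenyl) ether would have to outlast four acetals on the last, air-sensitive intermediate, and the ring closure would hang on which acetal happened to leave first.
The third would be the α-bromination that makes A3: an electrophilic bromine source would meet a trisubstituted olefin and an electron-rich arene only to install a leaving group.

**Plan of the new route**
Cuts: the O3 benzoate last; ring C at O1–C8a (not O1–C2), which takes O1 off ring A and leaves a plain catechol; then C2–C3 (aldol), giving 3,4-dihydroxyacetophenone (ring A, C4, C3) and a 3-O-prenylated protocatechualdehyde (ring B, C2).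
Enabling feature: on ring A, O1 at C8a is para to the C6 hydroxyl and C8a is β to the C7 oxygen, so ring A without O1 is a 4-acylcatechol whose o-quinone is electrophilic at C8a, within reach of the C2 enol oxygen of a 1,3-diketone.
Order of rings: ring B and an ordinary catechol are bought; ring C is closed on the non-aromatic o-quinone; the aromatic 1,2,4-trioxygenated ring A arises last, by tautomerisation, and is never a building block.
The weak steps cannot occur: the C3-oxygenated diketone comes from aldol addition, oxidation and enolate oxygenation (no acyl shift), no mineral acid or acetal follows the prenylation (silyl ethers leave with fluoride, the benzoate with ammonia), and nothing is halogenated.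

Key step: step 8

Remark: flavone numbering is used (O1, C2, C3, C4, C4a, C5 to C8, C8a; ring B primed). The target has no stereocenter; the carbinol and C3 stereocenters that arise on the way are formed racemic and vanish again.

Step 1
Reactants: 1 1-(3,4-dihydroxyphenyl)ethanone
Product: 2 1-[3,4-bis(tert-butyldimethylsilyloxy)phenyl]ethanone
Conditions: TBSCl (2.3 equiv), imidazole (5 equiv), DMF, rt
Reagents that add atoms: tert-butyldimethylsilyl chloride, CC(C)(C)[Si](C)(C)Cl
Why: Imidazole-promoted O-silylation (silyl ether formation) of both phenols should make the catechol inert to the base and the oxidants of steps 4 to 6 while staying removable with fluoride, without mineral acid.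

Step 2
Reactants: 3 3,4-dihydroxybenzaldehyde; 4 prenyl bromide (1-bromo-3-methylbut-2-ene)
Product: 5 4-hydroxy-3-(3-methylbut-2-enyloxy)benzaldehyde
Conditions: NaH (2.1 equiv), DMSO, 20 °C; then 4 (1.0 equiv), 20 °C; AcOH quench
Reagents that add atoms: none
Why: Regioselective Williamson ether synthesis on the catecholate dianion, in which the 4-oxide is delocalised into the para formyl group so that the more nucleophilic 3-oxide should take the single equivalent of the primary allylic bromide by SN2 and the prenyl group lands on O3' without any protecting group.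

Step 3
Reactants: 5 4-hydroxy-3-(3-methylbut-2-enyloxy)benzaldehyde
Product: 6 4-(tert-butyldimethylsilyloxy)-3-(3-methylbut-2-enyloxy)benzaldehyde
Conditions: TBSCl (1.2 equiv), imidazole (2.5 equiv), DMF, rt
Reagents that add atoms: tert-butyldimethylsilyl chloride, CC(C)(C)[Si](C)(C)Cl
Why: Silyl ether formation on the remaining acidic phenol keeps the aldehyde electrophilic in step 4 (a para phenoxide would deactivate it) and the group leaves together with the other silyl ethers in step 7.

Step 4
Reactants: 2 1-[3,4-bis(tert-butyldimethylsilyloxy)phenyl]ethanone; 6 4-(tert-butyldimethylsilyloxy)-3-(3-methylbut-2-enyloxy)benzaldehyde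
Product: 7 1-[3,4-bis(tert-butyldimethylsilyloxy)phenyl]-3-[4-(tert-butyldimethylsilyloxy)-3-(3-methylbut-2-enyloxy)phenyl]-3-hydroxypropan-1-one (racemic)
Conditions: LiN(SiMe3)2 (1.1 equiv), THF, −78 °C; then 6, −78 °C; AcOH quench at −78 °C
Reagents that add atoms: none
Why: Directed aldol addition, in which the lithium enolate of methyl ketone 2 adds to the non-enolisable aldehyde 6 to form the C2–C3 bond, the cold quench prevents retro-aldol cleavage and dehydration, and the carbinol stereocenter is formed racemic and removed in step 5.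

Step 5
Reactants: 7 1-[3,4-bis(tert-butyldimethylsilyloxy)phenyl]-3-[4-(tert-butyldimethylsilyloxy)-3-(3-methylbut-2-enyloxy)phenyl]-3-hydroxypropan-1-one
Product: 8 1-[3,4-bis(tert-butyldimethylsilyloxy)phenyl]-3-[4-(tert-butyldimethylsilyloxy)-3-(3-methylbut-2-enyloxy)phenyl]propane-1,3-dione
Conditions: IBX (2.5 equiv), EtOAc, 75 °C
Reagents that add atoms: none
Why: IBX oxidation of a β-hydroxy ketone to the 1,3-diketone, a reagent known to stop there without oxidising the central carbon, should leave the silyl ethers, the aryl prenyl ether and the olefin untouched under neutral conditions.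

Step 6
Reactants: 8 1-[3,4-bis(tert-butyldimethylsilyloxy)phenyl]-3-[4-(tert-butyldimethylsilyloxy)-3-(3-methylbut-2-enyloxy)phenyl]propane-1,3-dione
Product: 9 1-[3,4-bis(tert-butyldimethylsilyloxy)phenyl]-3-[4-(tert-butyldimethylsilyloxy)-3-(3-methylbut-2-enyloxy)phenyl]-1,3-dioxopropan-2-yl benzoate (racemic)
Conditions: NaH (1.0 equiv), THF, 0 °C; then (PhCO2)2 (1.05 equiv), 0 °C → rt
Reagents that add atoms: dibenzoyl peroxide, O=C(OOC(=O)c1ccccc1)c1ccccc1
Why: Electrophilic α-benzoyloxylation of a 1,3-dicarbonyl enolate, in which the sodium enolate of 8 attacks the O–O bond of the peroxide at oxygen and places the future O3 on C3 already masked as a benzoate, with a reagent that ignores the olefin and the arenes and a new stereocenter that is racemic and lost in step 8.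

Step 7
Reactants: 9 1-[3,4-bis(tert-butyldimethylsilyloxy)phenyl]-3-[4-(tert-butyldimethylsilyloxy)-3-(3-methylbut-2-enyloxy)phenyl]-1,3-dioxopropan-2-yl benzoate
Product: 10 1-(3,4-dihydroxyphenyl)-3-[4-hydroxy-3-(3-methylbut-2-enyloxy)phenyl]-1,3-dioxopropan-2-yl benzoate (racemic)
Conditions: KHF2 (6 equiv), MeOH, rt
Reagents that add atoms: none
Why: Fluoride-mediated cleavage of phenolic silyl ethers with mildly acidic KHF2 is selective for aryl O–Si bonds and should free the three phenols while the benzoate, the diketone and the acid-sensitive prenyl ether remain.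

Step 8
Reactants: 10 1-(3,4-dihydroxyphenyl)-3-[4-hydroxy-3-(3-methylbut-2-enyloxy)phenyl]-1,3-dioxopropan-2-yl benzoate
Product: 12 6,7-dihydroxy-2-[4-hydroxy-3-(3-methylbut-2-enyloxy)phenyl]-4-oxo-4H-chromen-3-yl benzoate, via ring A o-quinone 11 (not isolated)
Conditions: graphite felt anode, Pt cathode, divided cell, +0.45 V vs Ag/AgCl, 2.1 F/mol, 0.2 M NaOAc–AcOH (pH 5.5)/MeCN 1:1, 20 °C, Ar; then aq Na2S2O4 wash
Reagents that add atoms: none
Why: Proposed new method: at the anode the catechol of ring A, by far the most easily oxidised group in 10, loses two electrons and two protons to give o-quinone 11, the enol oxygen on C2 of the 2-benzoyloxy-1,3-diketone adds to C8a, the β-carbon of the C7 carbonyl (intramolecular oxa-Michael addition), and tautomerisation of the adduct re-forms the aromatic ring A as the 6,7-catechol of 12, so that one dehydrogenation makes the O1–C8a bond, ring C and the 1,2,4-trioxygenated ring A. The closest known reaction types are the anodic synthesis of 5,6-dihydroxybenzofurans from catechols and 1,3-dicarbonyl compounds, which ends with the same addition of an enol oxygen to an electrogenerated o-quinone, the cyclisation of dopaquinone, and the oxidative cyclisation of maclurin-type 3',4'-dihydroxybenzophenones to 6,7-dihydroxyxanthones; new is the use of an aryl 1,3-diketone enol to close a 4-pyranone. Ring C closes in the 6-exo-trig mode, since the attacked C8=C8a bond lies outside the new ring. No stereocenter is formed, and the C3 stereocenter of 10 disappears on enolisation. The step needs oxidation of ring A only, which the controlled potential below the wave of the acylated guaiacol of ring B and far below that of the olefin should secure; attack at C8a and not at C5, secured because C8a is the 1,4-position of the C7 carbonyl and para to the C6 oxygen whereas C5 is the α-carbon of the C6 carbonyl; and closure through the enol oxygen and not through O3 in a five-membered mode, secured by the benzoate on O3. Over-oxidation of 12 should be limited by the electron-poor pyranone now conjugated to the catechol, by stopping at the theoretical charge, and by the dithionite wash, which returns any product quinone to the catechol.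

Step 9
Reactants: 12 6,7-dihydroxy-2-[4-hydroxy-3-(3-methylbut-2-enyloxy)phenyl]-4-oxo-4H-chromen-3-yl benzoate
Product: 13 3,6,7-trihydroxy-2-[4-hydroxy-3-(3-methylbut-2-enyloxy)phenyl]-4H-chromen-4-one
Conditions: NH3 (7 M in MeOH), 0 °C → rt, degassed, Ar; then AcOH
Reagents that add atoms: none
Why: Ammonolysis of an enol ester, in which the 3-O-benzoate of a flavonol, the ester of an acidic phenol-like enol, should be cleaved by ammonia to benzamide and the free 3-hydroxyl under conditions that leave the prenyl ether and the pyranone intact, with argon guarding the catecholate against autoxidation.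

**Compound list**

1 | 1-(3,4-dihydroxyphenyl)ethanone | CC(=O)c1ccc(O)c(O)c1 | starting material
2 | 1-[3,4-bis(tert-butyldimethylsilyloxy)phenyl]ethanone | CC(=O)c1ccc(O[Si](C)(C)C(C)(C)C)c(O[Si](C)(C)C(C)(C)C)c1 | intermediate
3 | 3,4-dihydroxybenzaldehyde | O=Cc1ccc(O)c(O)c1 | starting material
4 | prenyl bromide (1-bromo-3-methylbut-2-ene) | CC(C)=CCBr | starting material
5 | 4-hydroxy-3-(3-methylbut-2-enyloxy)benzaldehyde | CC(C)=CCOc1cc(C=O)ccc1O | intermediate
6 | 4-(tert-butyldimethylsilyloxy)-3-(3-methylbut-2-enyloxy)benzaldehyde | CC(C)=CCOc1cc(C=O)ccc1O[Si](C)(C)C(C)(C)C | intermediate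
7 | 1-[3,4-bis(tert-butyldimethylsilyloxy)phenyl]-3-[4-(tert-butyldimethylsilyloxy)-3-(3-methylbut-2-enyloxy)phenyl]-3-hydroxypropan-1-one (racemic) | CC(C)=CCOc1cc(C(O)CC(=O)c2ccc(O[Si](C)(C)C(C)(C)C)c(O[Si](C)(C)C(C)(C)C)c2)ccc1O[Si](C)(C)C(C)(C)C | intermediate
8 | 1-[3,4-bis(tert-butyldimethylsilyloxy)phenyl]-3-[4-(tert-butyldimethylsilyloxy)-3-(3-methylbut-2-enyloxy)phenyl]propane-1,3-dione | CC(C)=CCOc1cc(C(=O)CC(=O)c2ccc(O[Si](C)(C)C(C)(C)C)c(O[Si](C)(C)C(C)(C)C)c2)ccc1O[Si](C)(C)C(C)(C)C | intermediate
9 | 1-[3,4-bis(tert-butyldimethylsilyloxy)phenyl]-3-[4-(tert-butyldimethylsilyloxy)-3-(3-methylbut-2-enyloxy)phenyl]-1,3-dioxopropan-2-yl benzoate (racemic) | CC(C)=CCOc1cc(C(=O)C(OC(=O)c2ccccc2)C(=O)c2ccc(O[Si](C)(C)C(C)(C)C)c(O[Si](C)(C)C(C)(C)C)c2)ccc1O[Si](C)(C)C(C)(C)C | intermediate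
10 | 1-(3,4-dihydroxyphenyl)-3-[4-hydroxy-3-(3-methylbut-2-enyloxy)phenyl]-1,3-dioxopropan-2-yl benzoate (racemic) | CC(C)=CCOc1cc(C(=O)C(OC(=O)c2ccccc2)C(=O)c2ccc(O)c(O)c2)ccc1O | intermediate
11 | 1-(3,4-dioxocyclohexa-1,5-dien-1-yl)-3-[4-hydroxy-3-(3-methylbut-2-enyloxy)phenyl]-1,3-dioxopropan-2-yl benzoate (ring A o-quinone, not isolated) | CC(C)=CCOc1cc(C(=O)C(OC(=O)c2ccccc2)C(=O)C2=CC(=O)C(=O)C=C2)ccc1O | intermediate
12 | 6,7-dihydroxy-2-[4-hydroxy-3-(3-methylbut-2-enyloxy)phenyl]-4-oxo-4H-chromen-3-yl benzoate | CC(C)=CCOc1cc(-c2oc3cc(O)c(O)cc3c(=O)c2OC(=O)c2ccccc2)ccc1O | intermediate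
13 | 3,6,7-trihydroxy-2-[4-hydroxy-3-(3-methylbut-2-enyloxy)phenyl]-4H-chromen-4-one (CNP0086069.0) | CC(C)=CCOc1cc(-c2oc3cc(O)c(O)cc3c(=O)c2O)ccc1O | target

Total step count: 9. Longest linear sequence: 8 steps (3 → 5 → 6 → 7 → 8 → 9 → 10 → 12 → 13); the other branch is one step (1 → 2).

**Steps most likely to fail**

1. Step 8 (proposed new method). The product catechol may be oxidised further at the electrode, the o-quinone may be captured by water or acetate before the enol oxygen arrives, or the ring may close at C5. The fallback uses known chemistry, sets out from ketone 2 and returns at 12. Ring bromination of 2 with NBS in MeCN, para to the 3-silyloxy group, should give bromo ketone F1. Aldol addition of its lithium enolate to 6, IBX oxidation and NaH/dibenzoyl peroxide, as in steps 4 to 6, would give bromo aldol adduct F2, bromo diketone F3 and bromo diketone benzoate F4. A copper-catalysed intramolecular Ullmann-type O-arylation of the diketone enolate (CuI, 1,10-phenanthroline, K3PO4, toluene, 90 °C), the established closure of 1-(2-bromoaryl)-1,3-diketones to flavones, would then form O1–C8a by substitution instead of oxidation and give tris-silyl flavone benzoate F5. KHF2 in MeOH would return to 12.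

2. Step 2. Alkylation may occur at the 4-oxygen, at both oxygens or at carbon. The fallback sets out from prenyl bromide 4 and returns at 5. Bromide 4 would alkylate the only hydroxyl of commercial 4-fluoro-3-hydroxybenzaldehyde F6 (K2CO3, DMF) to give fluoro prenyl ether F7, in which the positions of the two oxygens are fixed by construction. Nucleophilic aromatic substitution of the fluoride para to the formyl group by the alkoxide of 2-(methylsulfonyl)ethanol (NaH, DMF) would give sulfonylethyl aryl ether F8, which is not isolated, and β-elimination of methyl vinyl sulfone in the same flask would give 5.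

3. Step 6. A second oxygenation at C3 may occur, or silyl groups may be lost to the enolate and the benzoate formed. The fallback sets out from 8 and returns at 9. Diazo transfer to 8 (4-acetamidobenzenesulfonyl azide, Et3N, MeCN) would give diazo diketone F9. Rh2(OAc)4-catalysed insertion of the carbenoid into the O–H bond of benzoic acid (CH2Cl2, rt) would give 9 without an enolate or a peroxide.

**Further compounds**

F1 | step 8 | 1-[2-bromo-4,5-bis(tert-butyldimethylsilyloxy)phenyl]ethanone | CC(=O)c1cc(O[Si](C)(C)C(C)(C)C)c(O[Si](C)(C)C(C)(C)C)cc1Br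
F2 | step 8 | 1-[2-bromo-4,5-bis(tert-butyldimethylsilyloxy)phenyl]-3-[4-(tert-butyldimethylsilyloxy)-3-(3-methylbut-2-enyloxy)phenyl]-3-hydroxypropan-1-one (racemic) | CC(C)=CCOc1cc(C(O)CC(=O)c2cc(O[Si](C)(C)C(C)(C)C)c(O[Si](C)(C)C(C)(C)C)cc2Br)ccc1O[Si](C)(C)C(C)(C)C
F3 | step 8 | 1-[2-bromo-4,5-bis(tert-butyldimethylsilyloxy)phenyl]-3-[4-(tert-butyldimethylsilyloxy)-3-(3-methylbut-2-enyloxy)phenyl]propane-1,3-dione | CC(C)=CCOc1cc(C(=O)CC(=O)c2cc(O[Si](C)(C)C(C)(C)C)c(O[Si](C)(C)C(C)(C)C)cc2Br)ccc1O[Si](C)(C)C(C)(C)C
F4 | step 8 | 1-[2-bromo-4,5-bis(tert-butyldimethylsilyloxy)phenyl]-3-[4-(tert-butyldimethylsilyloxy)-3-(3-methylbut-2-enyloxy)phenyl]-1,3-dioxopropan-2-yl benzoate (racemic) | CC(C)=CCOc1cc(C(=O)C(OC(=O)c2ccccc2)C(=O)c2cc(O[Si](C)(C)C(C)(C)C)c(O[Si](C)(C)C(C)(C)C)cc2Br)ccc1O[Si](C)(C)C(C)(C)C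
F5 | step 8 | 6,7-bis(tert-butyldimethylsilyloxy)-2-[4-(tert-butyldimethylsilyloxy)-3-(3-methylbut-2-enyloxy)phenyl]-4-oxo-4H-chromen-3-yl benzoate | CC(C)=CCOc1cc(-c2oc3cc(O[Si](C)(C)C(C)(C)C)c(O[Si](C)(C)C(C)(C)C)cc3c(=O)c2OC(=O)c2ccccc2)ccc1O[Si](C)(C)C(C)(C)C
F6 | step 2 | 4-fluoro-3-hydroxybenzaldehyde | O=Cc1ccc(F)c(O)c1
F7 | step 2 | 4-fluoro-3-(3-methylbut-2-enyloxy)benzaldehyde | CC(C)=CCOc1cc(C=O)ccc1F
F8 | step 2 | 4-[2-(methylsulfonyl)ethoxy]-3-(3-methylbut-2-enyloxy)benzaldehyde | CC(C)=CCOc1cc(C=O)ccc1OCCS(C)(=O)=O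
F9 | step 6 | 1-[3,4-bis(tert-butyldimethylsilyloxy)phenyl]-3-[4-(tert-butyldimethylsilyloxy)-3-(3-methylbut-2-enyloxy)phenyl]-2-diazopropane-1,3-dione | CC(C)=CCOc1cc(C(=O)C(=[N+]=[N-])C(=O)c2ccc(O[Si](C)(C)C(C)(C)C)c(O[Si](C)(C)C(C)(C)C)c2)ccc1O[Si](C)(C)C(C)(C)C
A1 | direct plan | 2,4,5-trihydroxybenzaldehyde | O=Cc1cc(O)c(O)cc1O
A2 | direct plan | 2,4,5-tris(methoxymethoxy)benzoic acid | OC(=O)c1cc(OCOC)c(OCOC)cc1OCOC
A3 | direct plan | 2-bromo-1-[4-(methoxymethoxy)-3-(3-methylbut-2-enyloxy)phenyl]ethanone | BrCC(=O)c1ccc(OCOC)c(OCC=C(C)C)c1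
A4 | direct plan | 2-[4-(methoxymethoxy)-3-(3-methylbut-2-enyloxy)phenyl]-2-oxoethyl 2,4,5-tris(methoxymethoxy)benzoate | CC(C)=CCOc1cc(C(=O)COC(=O)c2cc(OCOC)c(OCOC)cc2OCOC)ccc1OCOC
A5 | direct plan | 2-hydroxy-1-[4-(methoxymethoxy)-3-(3-methylbut-2-enyloxy)phenyl]-3-[2,4,5-tris(methoxymethoxy)phenyl]propane-1,3-dione | CC(C)=CCOc1cc(C(=O)C(O)C(=O)c2cc(OCOC)c(OCOC)cc2OCOC)ccc1OCOC
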